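**Retrosynthetic overview**
- The target comes from a bromo-oxane that carries a 4-methylcyclohex-3-enyl group; the ring chlorine and tertiary bromine are added last (chlorohydrin, then OH→Br with retention, then desilylation).
- Both rings of that compound are made in one flask from isoprene and an acyclic α′-siloxy vinyl ketone: Diels–Alder (cyclohexene first), methyl addition, then 6-endo bromoetherification (oxane second).
- The vinyl ketone comes from 6-methylhept-5-en-2-one by enamine α-oxygenation, silylation and α-methylenation.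
- Stereocontrol runs in this order: organocatalyst (oxane C3), Diels–Alder catalyst (cyclohexane C1), Felkin–Anh addition (oxane C2), chair cyclisation (oxane C5), trans-diaxial halogenation (cyclohexane C3 and C4).

Assumption: the SMILES is read as (2S,3S,5S)-5-bromo-2-[(1R,3S,4S)-4-bromo-3-chloro-4-methylcyclohexyl]-2,6,6-trimethyloxan-3-ol (tertiary Br and secondary Cl trans-diaxial, Br cis to the oxanyl group); bulk reagents and catalysts count as commercial.

**Step 1**
Reactants: 1 6-methylhept-5-en-2-one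
Product: 3 (3S)-3-hydroxy-6-methylhept-5-en-2-one, via aminoxy ketone 2 (not isolated)
Conditions: PhNO (slow addition), D-proline (20 mol%), CHCl3, 4 °C; then CuSO4·5H2O (30 mol%), MeOH, 0 °C
Reagents that add atoms: nitrosobenzene (O=Nc1ccccc1)
Why: Proline-catalysed α-aminoxylation (enamine catalysis, O-selective nitroso aldol) goes through the more substituted E-enamine, D-proline delivers oxygen to the face that gives 3S, and copper-mediated N–O cleavage then frees the α-hydroxy ketone without touching the stereocentre.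

**Step 2**
Reactants: 3 (3S)-3-hydroxy-6-methylhept-5-en-2-one
Product: 4 (3S)-3-{[tert-butyl(dimethyl)silyl]oxy}-6-methylhept-5-en-2-one
Conditions: TBSCl, imidazole, DMF, 0 °C → rt
Reagents that add atoms: tert-butyldimethylsilyl chloride (CC(C)(C)[Si](C)(C)Cl)
Why: Silyl ether formation at the only hydroxyl gives a bulky, non-chelating group that later enforces Felkin–Anh addition and cannot close a five-membered bromo-ether; the stereocentre is untouched.

**Step 3**
Reactants: 4 (3S)-3-{[tert-butyl(dimethyl)silyl]oxy}-6-methylhept-5-en-2-one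
Product: 7 (4S)-4-{[tert-butyl(dimethyl)silyl]oxy}-7-methylocta-1,6-dien-3-one, via Mannich base 5 (not isolated), via ammonium iodide 6 (not isolated)
Conditions: LiN(iPr)2, THF, −78 °C; [CH2=NMe2]I, −78 → 0 °C; then MeI, rt; then aq. NaHCO3, CH2Cl2, rt
Reagents that add atoms: N,N-dimethylmethyleneiminium iodide (C=[N+](C)C.[I-])
Why: Kinetic deprotonation occurs at the methyl group, the enolate is trapped in a Mannich reaction, and quaternisation followed by E1cB (Hofmann-type) elimination gives the vinyl ketone (α-methylenation); C4 is never deprotonated and keeps its configuration.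

**Step 4**
Reactants: 7 (4S)-4-{[tert-butyl(dimethyl)silyl]oxy}-7-methylocta-1,6-dien-3-one; 8 isoprene (2-methylbuta-1,3-diene)
Product: 11 tert-butyl({(2S,3S,5S)-5-bromo-2,6,6-trimethyl-2-[(1R)-4-methylcyclohex-3-en-1-yl]oxan-3-yl}oxy)dimethylsilane, via cycloadduct ketone 9 (not isolated), via tertiary alcohol 10 (not isolated)
Conditions: 8 (3 equiv), (3aS)-1-(2-methylphenyl)-3,3-diphenyltetrahydro-1H,3H-pyrrolo[1,2-c][1,3,2]oxazaborole protonated by HN(SO2CF3)2 (20 mol%), toluene, −78 → −40 °C; then MeLi (Et2O), −78 °C; then AcOH, excess 8 stripped in vacuo, (CF3)2CHOH, NBS, −20 → 0 °C; one flask, no work-up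
Reagents that add atoms: methyllithium ([Li]C); N-bromosuccinimide (O=C1CCC(=O)N1Br)
Why: Three established reactions run back to back: the oxazaborolidinium-catalysed enantioselective Diels–Alder reaction gives the para adduct and its catalyst-controlled face selectivity sets C1 of the cyclohexene (R); Felkin–Anh 1,2-addition of methyllithium anti to the siloxy group sets the tertiary carbinol (S); and 6-endo (Markovnikov) bromoetherification of that alcohol onto the prenyl double bond closes the oxane through a chair with cyclohexenyl and bromine equatorial, which sets C5 (S).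

**Step 5**
Reactants: 11 tert-butyl({(2S,3S,5S)-5-bromo-2,6,6-trimethyl-2-[(1R)-4-methylcyclohex-3-en-1-yl]oxan-3-yl}oxy)dimethylsilane
Product: 12 (1S,2S,4R)-4-[(2S,3S,5S)-5-bromo-3-{[tert-butyl(dimethyl)silyl]oxy}-2,6,6-trimethyloxan-2-yl]-2-chloro-1-methylcyclohexan-1-ol
Conditions: NCS, acetone/H2O (4:1), 0 °C → rt
Reagents that add atoms: N-chlorosuccinimide (O=C1CCC(=O)N1Cl); water (O)
Why: Chlorohydrin formation: water opens the chloronium ion trans-diaxially at the tertiary carbon (Markovnikov and Fürst–Plattner agree for the half-chair with the oxanyl group equatorial, as in the halohydrin of limonene), which places chlorine trans and hydroxyl cis to the oxanyl group (1S,2S).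

**Step 6**
Reactants: 12 (1S,2S,4R)-4-[(2S,3S,5S)-5-bromo-3-{[tert-butyl(dimethyl)silyl]oxy}-2,6,6-trimethyloxan-2-yl]-2-chloro-1-methylcyclohexan-1-ol
Product: 13 tert-butyl({(2S,3S,5S)-5-bromo-2-[(1R,3S,4S)-4-bromo-3-chloro-4-methylcyclohexyl]-2,6,6-trimethyloxan-3-yl}oxy)dimethylsilane
Conditions: TMSBr (1.5 equiv), CH2Cl2, −40 → 0 °C
Reagents that add atoms: bromotrimethylsilane (C[Si](C)(C)Br)
Why: SN1 substitution of the tertiary alcohol under neighbouring-group control: the silylated hydroxyl ionises to a cation bridged by the anti-periplanar axial chlorine, bromide enters axially trans to chlorine with net retention (4S), and any tertiary chloride/secondary bromide from attack at the other carbon equilibrates to the same diaxial product by the 1,2-interchange of vicinal dihalides.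

**Step 7**
Reactants: 13 tert-butyl({(2S,3S,5S)-5-bromo-2-[(1R,3S,4S)-4-bromo-3-chloro-4-methylcyclohexyl]-2,6,6-trimethyloxan-3-yl}oxy)dimethylsilane
Product: 14 (2S,3S,5S)-5-bromo-2-[(1R,3S,4S)-4-bromo-3-chloro-4-methylcyclohexyl]-2,6,6-trimethyloxan-3-ol
Conditions: HF·pyridine, THF, 0 °C
Reagents that add atoms: none
Why: Fluoride-induced desilylation under mildly acidic, base-free conditions leaves the tertiary bromide and the other halides alone and touches no stereocentre.

**Compound list**
1 | 6-methylhept-5-en-2-one | CC(=O)CCC=C(C)C | starting material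
2 | (3S)-6-methyl-3-[(phenylamino)oxy]hept-5-en-2-one | CC(=O)[C@@H](ONc1ccccc1)CC=C(C)C | intermediate
3 | (3S)-3-hydroxy-6-methylhept-5-en-2-one | CC(=O)[C@@H](O)CC=C(C)C | intermediate
4 | (3S)-3-{[tert-butyl(dimethyl)silyl]oxy}-6-methylhept-5-en-2-one | CC(=O)[C@@H](O[Si](C)(C)C(C)(C)C)CC=C(C)C | intermediate
5 | (4S)-4-{[tert-butyl(dimethyl)silyl]oxy}-1-(dimethylamino)-7-methyloct-6-en-3-one | CN(C)CCC(=O)[C@@H](O[Si](C)(C)C(C)(C)C)CC=C(C)C | intermediate
6 | (4S)-4-{[tert-butyl(dimethyl)silyl]oxy}-N,N,N,7-tetramethyl-3-oxooct-6-en-1-aminium iodide | C[N+](C)(C)CCC(=O)[C@@H](O[Si](C)(C)C(C)(C)C)CC=C(C)C.[I-] | intermediate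
7 | (4S)-4-{[tert-butyl(dimethyl)silyl]oxy}-7-methylocta-1,6-dien-3-one | C=CC(=O)[C@@H](O[Si](C)(C)C(C)(C)C)CC=C(C)C | intermediate
8 | isoprene (2-methylbuta-1,3-diene) | C=CC(C)=C | starting material
9 | (2S)-2-{[tert-butyl(dimethyl)silyl]oxy}-5-methyl-1-[(1R)-4-methylcyclohex-3-en-1-yl]hex-4-en-1-one | CC1=CC[C@@H](CC1)C(=O)[C@@H](O[Si](C)(C)C(C)(C)C)CC=C(C)C | intermediate
10 | (2S,3S)-3-{[tert-butyl(dimethyl)silyl]oxy}-6-methyl-2-[(1R)-4-methylcyclohex-3-en-1-yl]hept-5-en-2-ol | CC1=CC[C@@H](CC1)[C@](C)(O)[C@@H](O[Si](C)(C)C(C)(C)C)CC=C(C)C | intermediate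
11 | tert-butyl({(2S,3S,5S)-5-bromo-2,6,6-trimethyl-2-[(1R)-4-methylcyclohex-3-en-1-yl]oxan-3-yl}oxy)dimethylsilane | CC1(C)O[C@@](C)([C@@H]2CCC(C)=CC2)[C@@H](O[Si](C)(C)C(C)(C)C)C[C@@H]1Br | intermediate
12 | (1S,2S,4R)-4-[(2S,3S,5S)-5-bromo-3-{[tert-butyl(dimethyl)silyl]oxy}-2,6,6-trimethyloxan-2-yl]-2-chloro-1-methylcyclohexan-1-ol | CC1(C)O[C@@](C)([C@@H]2CC[C@](C)(O)[C@@H](Cl)C2)[C@@H](O[Si](C)(C)C(C)(C)C)C[C@@H]1Br | intermediate
13 | tert-butyl({(2S,3S,5S)-5-bromo-2-[(1R,3S,4S)-4-bromo-3-chloro-4-methylcyclohexyl]-2,6,6-trimethyloxan-3-yl}oxy)dimethylsilane | CC1(C)O[C@@](C)([C@@H]2CC[C@](C)(Br)[C@@H](Cl)C2)[C@@H](O[Si](C)(C)C(C)(C)C)C[C@@H]1Br | intermediate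
14 | (2S,3S,5S)-5-bromo-2-[(1R,3S,4S)-4-bromo-3-chloro-4-methylcyclohexyl]-2,6,6-trimethyloxan-3-ol | CC1(C)O[C@@](C)([C@@H]2CC[C@](C)(Br)[C@@H](Cl)C2)[C@@H](O)C[C@@H]1Br | target

**Total step count:** 7. **Longest linear sequence:** 7 (1 → 14).

**The three steps most likely to fail**

Step 4. Three things can go wrong: the sense and level of face selectivity in the cycloaddition of a hindered, chiral enone (the mirror-image catalyst is the first remedy), the Felkin ratio, and 5-exo or cineole-type closure competing with the 6-endo mode. The fallback sets out from 7 and comes back at 11. It separates the three events and puts the cycloaddition under two-point chelate control. HF·pyridine removes the silyl group of 7 to give (4S)-4-hydroxy-7-methylocta-1,6-dien-3-one F1. F1 binds Cu(OTf)2 with (R,R)-tert-butyl-bis(oxazoline) through ketone and hydroxyl and adds 8 to give (2S)-2-hydroxy-5-methyl-1-[(1R)-4-methylcyclohex-3-en-1-yl]hex-4-en-1-one F2; a wrong ring epimer is a separable diastereomer. TBSOTf with 2,6-lutidine returns 9, now isolated; MeLi with CeCl3 gives 10, purified from its epimer; 2,4,4,6-tetrabromocyclohexa-2,5-dienone in MeNO2 closes the oxane to 11.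

Step 5. Chloronium formation is less reversible than bromonium formation, so face selectivity is less self-correcting, and allylic chlorination can compete. The fallback sets out from 11 and comes back at 12. NBS in aqueous acetone, where reversible bromonium formation funnels to the diaxial Markovnikov product, gives (1S,2S,4R)-2-bromo-4-[(2S,3S,5S)-5-bromo-3-{[tert-butyl(dimethyl)silyl]oxy}-2,6,6-trimethyloxan-2-yl]-1-methylcyclohexan-1-ol F3. K2CO3 in MeOH closes it to the epoxide with oxygen cis to the oxanyl group, tert-butyl({(2S,3S,5S)-5-bromo-2,6,6-trimethyl-2-[(1R,3R,6S)-6-methyl-7-oxabicyclo[4.1.0]heptan-3-yl]oxan-3-yl}oxy)dimethylsilane F4. Pyridinium chloride in CH2Cl2 opens F4 trans-diaxially at the secondary carbon to give 12.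

Step 6. Ionisation next to chlorine is slow, elimination competes, and acid can reopen the doubly tertiary oxane ether. The fallback sets out from 11 and comes back at 13; it introduces the halogens in the reverse order and needs no strong acid. mCPBA epoxidises 11 on both faces. The epoxide with oxygen trans to the oxanyl group, tert-butyl({(2S,3S,5S)-5-bromo-2,6,6-trimethyl-2-[(1S,3R,6R)-6-methyl-7-oxabicyclo[4.1.0]heptan-3-yl]oxan-3-yl}oxy)dimethylsilane F5, is separated from its epimer F4, which is sent on to 12 as above. LiBr in AcOH opens F5 trans-diaxially at the tertiary carbon (Markovnikov and Fürst–Plattner agree) to give (1S,2S,5R)-2-bromo-5-[(2S,3S,5S)-5-bromo-3-{[tert-butyl(dimethyl)silyl]oxy}-2,6,6-trimethyloxan-2-yl]-2-methylcyclohexan-1-ol F6. SOCl2 with pyridine then replaces the secondary hydroxyl by chloride with retention through the bromonium ion formed by the anti-periplanar tertiary bromide, giving 13; gentle warming converges any rearranged bromochloride onto 13.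

**Further compounds**
F1 | step 4 | (4S)-4-hydroxy-7-methylocta-1,6-dien-3-one | C=CC(=O)[C@@H](O)CC=C(C)C
F2 | step 4 | (2S)-2-hydroxy-5-methyl-1-[(1R)-4-methylcyclohex-3-en-1-yl]hex-4-en-1-one | CC1=CC[C@@H](CC1)C(=O)[C@@H](O)CC=C(C)C
F3 | step 5 | (1S,2S,4R)-2-bromo-4-[(2S,3S,5S)-5-bromo-3-{[tert-butyl(dimethyl)silyl]oxy}-2,6,6-trimethyloxan-2-yl]-1-methylcyclohexan-1-ol | CC1(C)O[C@@](C)([C@@H]2CC[C@](C)(O)[C@@H](Br)C2)[C@@H](O[Si](C)(C)C(C)(C)C)C[C@@H]1Br
F4 | step 5 | tert-butyl({(2S,3S,5S)-5-bromo-2,6,6-trimethyl-2-[(1R,3R,6S)-6-methyl-7-oxabicyclo[4.1.0]heptan-3-yl]oxan-3-yl}oxy)dimethylsilane | CC1(C)O[C@@](C)([C@@H]2CC[C@]3(C)O[C@@H]3C2)[C@@H](O[Si](C)(C)C(C)(C)C)C[C@@H]1Br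
F5 | step 6 | tert-butyl({(2S,3S,5S)-5-bromo-2,6,6-trimethyl-2-[(1S,3R,6R)-6-methyl-7-oxabicyclo[4.1.0]heptan-3-yl]oxan-3-yl}oxy)dimethylsilane | CC1(C)O[C@@](C)([C@@H]2CC[C@@]3(C)O[C@H]3C2)[C@@H](O[Si](C)(C)C(C)(C)C)C[C@@H]1Br
F6 | step 6 | (1S,2S,5R)-2-bromo-5-[(2S,3S,5S)-5-bromo-3-{[tert-butyl(dimethyl)silyl]oxy}-2,6,6-trimethyloxan-2-yl]-2-methylcyclohexan-1-ol | CC1(C)O[C@@](C)([C@@H]2CC[C@](C)(Br)[C@@H](O)C2)[C@@H](O[Si](C)(C)C(C)(C)C)C[C@@H]1Br
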